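## Retrosynthetic overview
1. Target ⇒ acid-catalysed O12→O7 acetyl shift, C10 α-iodination and a double Lindlar reduction ⇒ a 12-acetoxy-7-hydroxycyclopentenone that carries both side chains as alkynes.
2. The only ring (C8–C12 bond) ⇒ conrotatory 4π closure of a 12-acetoxy-2-oxidopentadienyl cation. The cation comes from the 8,9-allene oxide of an acyclic C20 vinylallenol, as in the 8-lipoxygenase/allene oxide route to preclavulone A, but with C12 already oxygenated.
3. C6–C7 ⇒ catalytic asymmetric alkynylation of a vinylallenal with methyl hex-5-ynoate. C7 is the only stereocentre set by a reagent, and it relays to C8 and C12 during ring closure.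
4. Vinylallenal ⇒ but-3-yn-1-ol + a (Z)-β-iodoenol acetate (Sonogashira, then oxidation and propargyl–allenyl shift). The iodoenol acetate ⇒ deca-1,4-diyne ⇒ hept-1-yne + propargyl bromide.
5. Ring order: one carbocycle, formed in step 7 of 10.

Convention: prostanoid numbering (C1 = ester carbon, C20 = chain end) is used for all C20 compounds.
Assumption: the (S,S)-ProPhenol ligand is taken to send the alkynylzinc to the Si face of the vinylallenal in step 6. If an allenal shows the opposite sense, the (R,R)-ligand is used and nothing else changes.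

## Route

Step 1
Reactants: 1 hept-1-yne; 2 propargyl bromide (3-bromoprop-1-yne)
Product: 4 deca-1,4-diyne, via hept-1-ynylmagnesium bromide 3 (not isolated)
Conditions: EtMgBr (1.0 equiv), THF, 0 to 40 °C; then CuBr (5 mol%), 2 (1.1 equiv), 0 °C to rt
Reagents that add atoms: none
Why: Copper-catalysed SN2 coupling of an alkynyl Grignard reagent with propargyl bromide is the classical skipped-diyne synthesis, runs at or below room temperature so the 1,4-diyne does not slip into conjugation, and creates no stereocentre.

Step 2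
Reactants: 4 deca-1,4-diyne
Product: 5 1-iododeca-1,4-diyne
Conditions: NIS (1.1 equiv), AgNO3 (10 mol%), acetone, rt, dark
Reagents that add atoms: N-iodosuccinimide, O=C1CCC(=O)N1I
Why: Silver-catalysed electrophilic iodination of a terminal alkyne (through the silver acetylide) is specific for the sp C–H bond, so the internal alkyne and the doubly propargylic CH2 are untouched.

Step 3
Reactants: 5 1-iododeca-1,4-diyne
Product: 6 (Z)-1-iododec-1-en-4-yn-2-yl acetate
Conditions: AcOH (1.5 equiv), AuCl(PPh3)/AgPF6 (5 mol% each), toluene, rt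
Reagents that add atoms: acetic acid, CC(=O)O
Why: In this gold(I)-catalysed Markovnikov hydroacyloxylation of an iodoalkyne, acetate attacks the activated triple bond at C12 anti to the metal and protodeauration leaves O and I cis, so the (Z)-geometry that later puts the oxygen on the inside of the pentadienyl cation (and so defines C12) is fixed here, while the unpolarised dialkylalkyne does not react at room temperature.

Step 4
Reactants: 6 (Z)-1-iododec-1-en-4-yn-2-yl acetate; 7 but-3-yn-1-ol
Product: 8 (Z)-1-hydroxytetradec-5-ene-3,8-diyn-6-yl acetate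
Conditions: PdCl2(PPh3)2 (3 mol%), CuI (5 mol%), Et3N (3 equiv), THF, rt
Reagents that add atoms: none
Why: Sonogashira coupling of a vinyl iodide keeps the alkene geometry, the tertiary amine does not cleave the enol acetate, and the C4 alkynol brings in C7–C10 with the oxygen already on C7.

Step 5
Reactants: 8 (Z)-1-hydroxytetradec-5-ene-3,8-diyn-6-yl acetate
Product: 10 (5Z)-1-oxotetradeca-2,3,5-trien-8-yn-6-yl acetate (vinylallenal; racemic allene axis), via 3-ynal 9 (not isolated)
Conditions: DMP (1.2 equiv), CH2Cl2, 0 °C; aq NaHCO3 wash; crude + Et3N (10 mol%), CH2Cl2, 0 °C, 20 min; silica plug; used at once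
Reagents that add atoms: none
Why: Dess–Martin oxidation gives a 3-ynal whose C8 protons (between formyl and alkynyl groups) are acidic enough for catalytic triethylamine to effect the propargyl–allenyl 1,3-prototropic shift into conjugation with the aldehyde; further drift to a dienal is impossible because C11 is already sp2, and the racemic axis formed here does not matter because step 7 erases it.

Step 6
Reactants: 10 vinylallenal; 11 methyl hex-5-ynoate
Product: 13 methyl (7R,11Z)-12-acetoxy-7-hydroxyicosa-8,9,11-triene-5,14-diynoate (both allene-axis epimers; about 1:1), via alkynyl(methyl)zinc 12 (not isolated)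
Conditions: 11 (1.5 equiv), Me2Zn (1.6 equiv), (S,S)-ProPhenol (20 mol%), Ph3P=O (40 mol%), toluene, rt, 1 h; then 10, 0 °C; aq NH4Cl
Reagents that add atoms: none
Why: The Zn–ProPhenol catalytic asymmetric alkynylation (a dinuclear zinc alkynylide addition developed for unsaturated aldehydes) adds 12 in 1,2 fashion to the formyl group without touching the ester or the enol acetate, and Si-face delivery sets C7 as R, the spatial arrangement that is named 7S once C5≡C6 has become an alkene.

Step 7
Reactants: 13 methyl (7R,11Z)-12-acetoxy-7-hydroxyicosa-8,9,11-triene-5,14-diynoate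
Product: 16 methyl (7R,8R,12R)-12-acetoxy-7-hydroxy-9-oxoprost-10-ene-5,14-diynoate, via 8,9-allene oxide 14 (not isolated), via 2-oxidopentadienyl cation 15 (not isolated)
Conditions: VO(acac)2 (10 mol%), t-BuOOH (5.5 M in decane, 1.3 equiv), 4 Å MS, CH2Cl2 (0.02 M), −20 °C to rt
Reagents that add atoms: tert-butyl hydroperoxide, CC(C)(C)OO
Why: Proposed new method: the C7 vanadate delivers oxygen to the proximal C8=C9 bond from the side of H10 (hydroxyl-directed epoxidation of an α-allenol; the alkynes, the enol acetate and the ester are not allylic-alcohol olefins and are left alone, and a stray attack on C9=C10 would open to the same cation); the metal-bound allene oxide 14 then opens, like the 8,9-allene oxide of the coral pathway, to the planar cation 15, which forgets both the allene axis and the C8 epoxide centre (non-enzymatic cyclisation of natural allene oxides likewise gives racemic cyclopentenones), so both epimers of 13 converge; 15 closes C8–C12 by thermal conrotatory 4π electrocyclisation with C7 and C13 outside and the acetoxy group inside (from the Z enol acetate), which makes the two chains trans and puts O12 cis to the C7 chain, while the six-membered O7–V–O9 (or O7–H···O9) chelate holds the C7–O bond in the cation plane so that C12 bonds to the C8 face bearing H7, anti to the alkynyl chain, giving 8R,12R from 7R; the closest known reaction type is the oxidative cyclisation of vinylallenes to cyclopentenones through vinyl allene oxides (peracid, or VO(acac)2/t-BuOOH on α-allenols), and closure of an oxygen-terminated 2-oxypentadienyl cation is the ring-forming event of the Piancatelli rearrangement.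

Step 8
Reactants: 16 methyl (7R,8R,12R)-12-acetoxy-7-hydroxy-9-oxoprost-10-ene-5,14-diynoate
Product: 17 methyl (5Z,7S,8R,12R,14Z)-12-acetoxy-7-hydroxy-9-oxoprosta-5,10,14-trienoate
Conditions: H2 (1 atm, stopped at 2.0 equiv), Lindlar catalyst, quinoline, EtOAc, 0 °C
Reagents that add atoms: none
Why: In this Lindlar syn semi-hydrogenation both internal alkynes bind the poisoned palladium far better than the enone or the new alkenes, each syn addition gives a Z alkene, and no stereocentre is touched (C7 changes from R to S only through CIP ranking).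

Step 9
Reactants: 17 methyl (5Z,7S,8R,12R,14Z)-12-acetoxy-7-hydroxy-9-oxoprosta-5,10,14-trienoate
Product: 18 methyl (5Z,7S,8R,12S,14Z)-12-acetoxy-7-hydroxy-10-iodo-9-oxoprosta-5,10,14-trienoate
Conditions: I2 (1.5 equiv), pyridine/CH2Cl2 (1:2), 0 °C to rt, dark; aq Na2S2O3
Reagents that add atoms: iodine, II
Why: This Johnson α-iodination of an enone (an addition–iodination–elimination sequence with pyridine as nucleophilic catalyst, known to work on 4,4-disubstituted cyclopentenones) is run while O12 is still acetylated and O7 is free, so neither iodoetherification of a homoallylic 12-OH nor E1cB loss of a 7-acetoxy group can compete, and pyridine-complexed iodine in the dark leaves the Z alkenes alone (C12 changes from R to S only through CIP ranking).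

Step 10
Reactants: 18 methyl (5Z,7S,8R,12S,14Z)-12-acetoxy-7-hydroxy-10-iodo-9-oxoprosta-5,10,14-trienoate
Product: 20 7-acetoxy-7,8-dihydroiodovulone I, via cyclic orthoacid 19 (not isolated)
Conditions: CSA (10 mol%), CH2Cl2, rt
Reagents that add atoms: none
Why: In this acid-catalysed intramolecular 1,3-O→O acyl migration, O12 and the C7 chain are cis on the ring as a result of step 7, so the 7-OH reaches the acetyl carbonyl through a six-membered ring; the shift from a crowded tertiary to a secondary oxygen is downhill, acid rather than base is used so that the new β-acetoxy ketone cannot eliminate by E1cB, and no stereocentre is touched because only acyl–oxygen bonds are made and broken.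

## Compound list
1 | hept-1-yne | CCCCCC#C | starting material
2 | propargyl bromide | C#CCBr | starting material
3 | hept-1-ynylmagnesium bromide (not isolated) | CCCCCC#C[Mg]Br | intermediate
4 | deca-1,4-diyne | CCCCCC#CCC#C | intermediate
5 | 1-iododeca-1,4-diyne | CCCCCC#CCC#CI | intermediate
6 | (Z)-1-iododec-1-en-4-yn-2-yl acetate | CCCCCC#CC/C(OC(C)=O)=C/I | intermediate
7 | but-3-yn-1-ol | C#CCCO | starting material
8 | (Z)-1-hydroxytetradec-5-ene-3,8-diyn-6-yl acetate | CCCCCC#CC/C(OC(C)=O)=C/C#CCCO | intermediate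
9 | (Z)-1-oxotetradec-5-ene-3,8-diyn-6-yl acetate (3-ynal, not isolated) | CCCCCC#CC/C(OC(C)=O)=C/C#CCC=O | intermediate
10 | (5Z)-1-oxotetradeca-2,3,5-trien-8-yn-6-yl acetate (vinylallenal, racemic axis) | CCCCCC#CC/C(OC(C)=O)=C/C=C=CC=O | intermediate
11 | methyl hex-5-ynoate | C#CCCCC(=O)OC | starting material
12 | methyl 6-(methylzincio)hex-5-ynoate (not isolated) | C[Zn]C#CCCCC(=O)OC | intermediate
13 | methyl (7R,11Z)-12-acetoxy-7-hydroxyicosa-8,9,11-triene-5,14-diynoate (both axis epimers) | CCCCCC#CC/C(OC(C)=O)=C/C=C=C[C@@H](O)C#CCCCC(=O)OC | intermediate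
14 | methyl (7S,9E,11Z)-12-acetoxy-8,9-epoxy-7-hydroxyicosa-9,11-diene-5,14-diynoate (8,9-allene oxide, both C8 epimers, not isolated) | CCCCCC#CC/C(OC(C)=O)=C/C=C1/OC1[C@@H](O)C#CCCCC(=O)OC | intermediate
15 | U-shaped C8–C12 12-acetoxy-2-oxidopentadienyl cation (zwitterion; C7 and C13 outside, OAc inside; not isolated) | CCCCCC#CC/C(OC(C)=O)=C/C=C(/[O-])[CH+][C@@H](O)C#CCCCC(=O)OC | intermediate
16 | methyl (7R,8R,12R)-12-acetoxy-7-hydroxy-9-oxoprost-10-ene-5,14-diynoate | CCCCCC#CC[C@@]1(OC(C)=O)C=CC(=O)[C@@H]1[C@H](C#CCCCC(=O)OC)O | intermediate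
17 | methyl (5Z,7S,8R,12R,14Z)-12-acetoxy-7-hydroxy-9-oxoprosta-5,10,14-trienoate | CCCCC/C=C\C[C@@]1(OC(C)=O)C=CC(=O)[C@@H]1[C@H](/C=C\CCCC(=O)OC)O | intermediate
18 | methyl (5Z,7S,8R,12S,14Z)-12-acetoxy-7-hydroxy-10-iodo-9-oxoprosta-5,10,14-trienoate | CCCCC/C=C\C[C@@]1(OC(C)=O)C=C(I)C(=O)[C@@H]1[C@H](/C=C\CCCC(=O)OC)O | intermediate
19 | cyclic orthoacid (2-hydroxy-2-methyl-1,3-dioxane bridging O7 and O12 of 18, not isolated) | CCCCC/C=C\C[C@@]12C=C(I)C(=O)[C@@H]1[C@H](/C=C\CCCC(=O)OC)OC(C)(O)O2 | intermediate
20 | 7-acetoxy-7,8-dihydroiodovulone I, methyl (5Z,7S,8R,12S,14Z)-7-acetoxy-12-hydroxy-10-iodo-9-oxoprosta-5,10,14-trienoate | CCCCC/C=C\C[C@@]1(O)C=C(I)C(=O)[C@@H]1[C@H](/C=C\CCCC(=O)OC)OC(C)=O | target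

## Step count and risks
Total steps: 10. Longest linear sequence: 10 (1 → 20). Compounds 2, 7 and 11 are bought.

**Step 7 (most likely to fail).** The acetoxy group may be too weak a donor, so that 14 is opened by t-BuOH or drifts to an enone before it closes. The 1,2-induction from C7 past a slim alkynyl group may also be modest.

The fallback turns the cation into a push–pull system and drops the metal. It sets out from 6 and comes back at 20.
- KOt-Bu (THF, −78 °C) cleaves the enol acetate with retention, and Et3SiCl traps the enolate as (Z)-triethyl[(1-iododec-1-en-4-yn-2-yl)oxy]silane F5.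
- Sonogashira coupling with 7 gives (Z)-6-(triethylsilyloxy)tetradec-5-ene-3,8-diyn-1-ol F6.
- TPAP/NMO followed by a trace of Et3N gives (5Z)-6-(triethylsilyloxy)tetradeca-2,3,5-trien-8-ynal F7.
- Alkynylation with 12 as in step 6 gives methyl (7R,11Z)-7-hydroxy-12-(triethylsilyloxy)icosa-8,9,11-triene-5,14-diynoate F8.
- Dimethyldioxirane (acetone/CH2Cl2, −78 °C), steered by a hydrogen bond to the 7-OH, attacks the electron-rich siloxydiene at C9=C10. The push of the silyloxy group opens the oxide to an enolate/silyloxocarbenium form of the same cation. This closes at low temperature to methyl (7R,8R,12R)-7-hydroxy-9-oxo-12-(triethylsilyloxy)prost-10-ene-5,14-diynoate F9.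
- Lindlar reduction gives methyl (5Z,7S,8R,12R,14Z)-7-hydroxy-9-oxo-12-(triethylsilyloxy)prosta-5,10,14-trienoate F10.
- I2/pyridine gives methyl (5Z,7S,8R,12S,14Z)-7-hydroxy-10-iodo-9-oxo-12-(triethylsilyloxy)prosta-5,10,14-trienoate F11.
- Ac2O/pyridine acetylates the only free hydroxyl to give methyl (5Z,7S,8R,12S,14Z)-7-acetoxy-10-iodo-9-oxo-12-(triethylsilyloxy)prosta-5,10,14-trienoate F12.
- HF·pyridine frees the tertiary alcohol to give 20.

**Step 10.** The 7-OH may not reach the hindered tertiary acetate under mild acid, or the equilibrium may stop short.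

The fallback replaces the isomerisation by solvolysis and re-acetylation. It sets out from 18 and comes back at 20.
- Sc(OTf)3 (10 mol%) in MeOH/H2O at rt removes the acetate by external methanolysis. The Lewis acid is chelated between the 7-OH and the acetate carbonyl. This gives methyl (5Z,7S,8R,12S,14Z)-7,12-dihydroxy-10-iodo-9-oxoprosta-5,10,14-trienoate F13.
- Ac2O/pyridine at 0 °C without DMAP then acetylates only the secondary 7-OH to give 20.

**Step 6 (together with the handling of 10).** The vinylallenal is at once a reactive diene and a dienophile, so it may dimerise, cycloisomerise or give low ee.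

The fallback avoids the aldehyde and sets C7 by reduction instead of addition. It sets out from 8 and comes back at 13.
- TEMPO/PhI(OAc)2 in aqueous MeCN gives (Z)-6-acetoxytetradec-5-ene-3,8-diynoic acid F1.
- Oxalyl chloride with catalytic DMF gives (Z)-6-acetoxytetradec-5-ene-3,8-diynoyl chloride F2.
- Base-free Pd(PPh3)4-catalysed Negishi acylation of the alkynylzinc 12 gives methyl (11Z)-12-acetoxy-7-oxoicos-11-ene-5,9,14-triynoate F3.
- A trace of Et3N moves this to the allenyl alkynyl ketone methyl (11Z)-12-acetoxy-7-oxoicosa-8,9,11-triene-5,14-diynoate F4.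
- (R)-Me-CBS/catecholborane at −78 °C, with the alkynyl arm as the small group, reduces it in 1,2 fashion to 13.

## Further compounds
F1 | step 6 | (Z)-6-acetoxytetradec-5-ene-3,8-diynoic acid | CCCCCC#CC/C(OC(C)=O)=C/C#CCC(=O)O
F2 | step 6 | (Z)-6-acetoxytetradec-5-ene-3,8-diynoyl chloride | CCCCCC#CC/C(OC(C)=O)=C/C#CCC(=O)Cl
F3 | step 6 | methyl (11Z)-12-acetoxy-7-oxoicos-11-ene-5,9,14-triynoate | CCCCCC#CC/C(OC(C)=O)=C/C#CCC(=O)C#CCCCC(=O)OC
F4 | step 6 | methyl (11Z)-12-acetoxy-7-oxoicosa-8,9,11-triene-5,14-diynoate | CCCCCC#CC/C(OC(C)=O)=C/C=C=CC(=O)C#CCCCC(=O)OC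
F5 | step 7 | (Z)-triethyl[(1-iododec-1-en-4-yn-2-yl)oxy]silane | CCCCCC#CC/C(O[Si](CC)(CC)CC)=C/I
F6 | step 7 | (Z)-6-(triethylsilyloxy)tetradec-5-ene-3,8-diyn-1-ol | CCCCCC#CC/C(O[Si](CC)(CC)CC)=C/C#CCCO
F7 | step 7 | (5Z)-6-(triethylsilyloxy)tetradeca-2,3,5-trien-8-ynal | CCCCCC#CC/C(O[Si](CC)(CC)CC)=C/C=C=CC=O
F8 | step 7 | methyl (7R,11Z)-7-hydroxy-12-(triethylsilyloxy)icosa-8,9,11-triene-5,14-diynoate | CCCCCC#CC/C(O[Si](CC)(CC)CC)=C/C=C=C[C@@H](O)C#CCCCC(=O)OC
F9 | step 7 | methyl (7R,8R,12R)-7-hydroxy-9-oxo-12-(triethylsilyloxy)prost-10-ene-5,14-diynoate | CCCCCC#CC[C@@]1(O[Si](CC)(CC)CC)C=CC(=O)[C@@H]1[C@H](C#CCCCC(=O)OC)O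
F10 | step 7 | methyl (5Z,7S,8R,12R,14Z)-7-hydroxy-9-oxo-12-(triethylsilyloxy)prosta-5,10,14-trienoate | CCCCC/C=C\C[C@@]1(O[Si](CC)(CC)CC)C=CC(=O)[C@@H]1[C@H](/C=C\CCCC(=O)OC)O
F11 | step 7 | methyl (5Z,7S,8R,12S,14Z)-7-hydroxy-10-iodo-9-oxo-12-(triethylsilyloxy)prosta-5,10,14-trienoate | CCCCC/C=C\C[C@@]1(O[Si](CC)(CC)CC)C=C(I)C(=O)[C@@H]1[C@H](/C=C\CCCC(=O)OC)O
F12 | step 7 | methyl (5Z,7S,8R,12S,14Z)-7-acetoxy-10-iodo-9-oxo-12-(triethylsilyloxy)prosta-5,10,14-trienoate | CCCCC/C=C\C[C@@]1(O[Si](CC)(CC)CC)C=C(I)C(=O)[C@@H]1[C@H](/C=C\CCCC(=O)OC)OC(C)=O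
F13 | step 10 | methyl (5Z,7S,8R,12S,14Z)-7,12-dihydroxy-10-iodo-9-oxoprosta-5,10,14-trienoate | CCCCC/C=C\C[C@@]1(O)C=C(I)C(=O)[C@@H]1[C@H](/C=C\CCCC(=O)OC)O
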